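**Plan**

- Retrosynthesis: remove the C5/C6 epoxide oxygen (leaving the 5E olefin), cut the C8 ester, then reconnect C1 to C6.
- Enabling feature: a bond between C1 and C6 turns the ten-membered lactone into a cyclohexane (C1–C6) bearing the trans C3/C4 diol of quinic acid, fused to a tetrahydropyran (O, C9, C8, C7, C6, C1); a tin substituent at C5 makes this bicycle a fragmentable stannyl hemiketal.
- Further cuts: C6–C7 (aldol) and C5–Sn (conjugate addition). The pieces are a trans-4,5-bis(silyloxy)cyclohexenone from quinic acid, a C7–C14 aldehyde from (E)-oct-2-en-1-ol, Bu3SnH, and the side-chain acid from (R)-2-methylbutanoic acid.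
- Forward order: carbocycle first, tin/aldol three-component coupling, tetrahydropyran by hemiketalisation, fusion of the two six-membered rings into the decanolide, C8 ester, epoxide last.
- Stereochemistry: C3/C4 from quinic acid; C8/C9 from Sharpless epoxidation plus invertive epoxide opening; C7 from the aldol (6,7-anti, 7,8-anti); 5E from the antiperiplanar fragmentation; the epoxide from Ti/D-(−)-tartrate epoxidation directed by C7–OH; the side-chain centre from the starting acid.

Key step: step 17

Assumption: locants C1–C14 follow the lactone (C1 = lactone carbonyl, C9 = ring carbon bearing pentyl); hemiketal 23 is drawn as its trans-fused anomer, which equilibrates with open form 22 and its C1 epimer, all of which feed the same fragmentation.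

**Route**

Step 1
Reactants: 1 (−)-quinic acid
Product: 2 methyl quinate 4,5-BDA diacetal (methyl ester; butane-2,3-diacetal across the trans O4/O5 pair; 1-OH and 3-OH free)
Conditions: butane-2,3-dione, HC(OMe)3, CSA (cat.), MeOH, reflux
Reagents that add atoms: butane-2,3-dione CC(=O)C(C)=O; methanol CO; trimethyl orthoformate COC(OC)OC
Why: Fischer esterification and butane-2,3-diacetal formation run in one pot; the diacetal selects the only trans-diequatorial diol, and its two new ketal carbons (S,S) are fixed thermodynamically by the anomeric effect (both methoxy groups axial on the trans-fused dioxane).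

Step 2
Reactants: 2 methyl quinate 4,5-BDA diacetal
Product: 3 BDA-protected triol (CH2OH in place of CO2Me)
Conditions: NaBH4, MeOH, 0 °C to rt
Reagents that add atoms: none
Why: Borohydride reduction of an α-hydroxy ester, activated by the neighbouring tertiary hydroxyl, should give the 1,2-diol without touching the diacetal.

Step 3
Reactants: 3 BDA-protected triol
Product: 4 BDA-protected 3-hydroxycyclohexanone
Conditions: NaIO4, THF/H2O, pH 7 buffer, 0 °C to rt
Reagents that add atoms: none
Why: Periodate glycol cleavage removes the exocyclic carbon as formaldehyde and leaves the C1 ketone; the 3-OH has no free vicinal partner and survives.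

Step 4
Reactants: 4 BDA-protected 3-hydroxycyclohexanone
Product: 6 BDA-protected (4R,5R)-4,5-dihydroxycyclohex-2-en-1-one, via mesylate 5 (not isolated)
Conditions: MsCl, Et3N, CH2Cl2, 0 °C to rt
Reagents that add atoms: none
Why: Mesylation of the β-hydroxy ketone followed by E1cB elimination gives the enone; only the unprotected 3-oxygen can leave, so the trans 4,5-dioxygenation is retained without ambiguity.

Step 5
Reactants: 6 BDA-protected enone
Product: 7 (4R,5R)-4,5-dihydroxycyclohex-2-en-1-one
Conditions: CF3CO2H/H2O (9:1), 0 °C, short contact, then evaporation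
Reagents that add atoms: none
Why: Acid-catalysed ketal hydrolysis frees the trans diol, and short contact at 0 °C should limit dehydration of the γ,δ-dihydroxy enone.

Step 6
Reactants: 7 (4R,5R)-4,5-dihydroxycyclohex-2-en-1-one
Product: 8 (4R,5R)-4,5-bis(tert-butyldimethylsilyloxy)cyclohex-2-en-1-one
Conditions: TBSOTf, 2,6-lutidine, CH2Cl2, −78 to 0 °C
Reagents that add atoms: tert-butyldimethylsilyl triflate CC(C)(C)[Si](C)(C)OS(=O)(=O)C(F)(F)F
Why: Silyl triflate silylation with a hindered base at low temperature avoids β-elimination; the rigid diacetal is exchanged for flexible silyl ethers because a locked diequatorial diol would hold the stannyl group axial after step 14, whereas silyl ethers let the ring adopt the all-equatorial chair needed in step 17.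

Step 7
Reactants: 9 (E)-oct-2-en-1-ol
Product: 10 (2S,3S)-2,3-epoxyoctan-1-ol
Conditions: Ti(OiPr)4 (cat.), L-(+)-diethyl tartrate (cat.), tBuOOH, 4 Å MS, CH2Cl2, −20 °C
Reagents that add atoms: tert-butyl hydroperoxide CC(C)(C)OO
Why: Sharpless asymmetric epoxidation; with L-(+)-tartrate an (E)-2-alken-1-ol gives the (2S,3S)-epoxide, which fixes the absolute configuration of the future C8 and, after inversion, C9.

Step 8
Reactants: 10 (2S,3S)-2,3-epoxyoctan-1-ol
Product: 11 (2S,3R)-1,2-dihydroxyoctan-3-yl benzoate
Conditions: Ti(OiPr)4 (1.5 equiv), PhCO2H, CH2Cl2, rt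
Reagents that add atoms: benzoic acid OC(=O)c1ccccc1
Why: Ti(OiPr)4-mediated opening of a 2,3-epoxy alcohol by a carboxylate occurs at C3 with inversion, giving the anti (2S,3R) arrangement required for C8/C9.

Step 9
Reactants: 11 (2S,3R)-1,2-dihydroxyoctan-3-yl benzoate
Product: 12 (1R)-1-[(4S)-2-(4-methoxyphenyl)-1,3-dioxolan-4-yl]hexyl benzoate (acetal carbon as a mixture of epimers)
Conditions: 4-MeOC6H4CH(OMe)2, PPTS (cat.), CH2Cl2, rt
Reagents that add atoms: 4-methoxybenzaldehyde dimethyl acetal COc1ccc(cc1)C(OC)OC
Why: Acid-catalysed transacetalisation closes the five-membered p-methoxybenzylidene acetal on the 1,2-diol; the new acetal carbon forms as a mixture that is erased in step 12.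

Step 10
Reactants: 12 acetal benzoate
Product: 13 (1R)-1-[(4S)-2-(4-methoxyphenyl)-1,3-dioxolan-4-yl]hexan-1-ol
Conditions: K2CO3 (cat.), MeOH, rt
Reagents that add atoms: none
Why: Base-catalysed transesterification (methanolysis) removes the benzoate while the acetal is inert to base.

Step 11
Reactants: 13 acetal alcohol
Product: 14 triethylsilyl ether of 13
Conditions: Et3SiCl, imidazole, CH2Cl2, 0 °C to rt
Reagents that add atoms: chlorotriethylsilane CC[Si](Cl)(CC)CC
Why: Standard silylation of the secondary alcohol; the triethylsilyl ether is chosen because it can later be cleaved in the presence of tert-butyldimethylsilyl ethers.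

Step 12
Reactants: 14 acetal triethylsilyl ether
Product: 15 (2S,3R)-2-(4-methoxybenzyloxy)-3-(triethylsilyloxy)octan-1-ol
Conditions: iBu2AlH, CH2Cl2, −78 to 0 °C
Reagents that add atoms: none
Why: Regioselective reductive opening of the p-methoxybenzylidene acetal: aluminium binds the less hindered primary oxygen, which is released as the alcohol, leaving the PMB group on the secondary (future C8) oxygen.

Step 13
Reactants: 15 primary alcohol
Product: 16 (2R,3R)-2-(4-methoxybenzyloxy)-3-(triethylsilyloxy)octanal
Conditions: PhI(OAc)2, TEMPO (cat.), CH2Cl2, rt; used at once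
Reagents that add atoms: none
Why: Oxoammonium (TEMPO) oxidation stops at the aldehyde and is mild enough not to epimerise the α-alkoxy centre.

Step 14
Reactants: 17 tributyltin hydride; 8 (4R,5R)-4,5-bis(tert-butyldimethylsilyloxy)cyclohex-2-en-1-one; 16 (2R,3R)-2-(4-methoxybenzyloxy)-3-(triethylsilyloxy)octanal
Product: 20 stannyl aldol ketone, via tributylstannyllithium 18 (not isolated), via lithium enolate 19 (not isolated)
Conditions: 17, LiN(iPr)2, THF, 0 °C; 8, −78 °C; 16, −78 °C; AcOH quench at −78 °C
Reagents that add atoms: none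
Why: Stannyl-anion conjugate addition followed by enolate aldol (three-component coupling): tin should enter at C5 anti to the C4 silyloxy group, the ring (E)-enolate should take up the aldehyde at C6 anti to tin through a closed Zimmerman–Traxler transition state (6,7-anti), and the aldehyde face should follow the polar Felkin–Anh/Cornforth model for the α-OPMB group (7,8-anti), so that C5, C6 and C7 are set in one operation, of which C5 and C6 are erased in step 17 and only their trans relation and C7 persist.

Step 15
Reactants: 20 stannyl aldol ketone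
Product: 21 C7 tert-butyldimethylsilyl ether of 20
Conditions: TBSOTf, 2,6-lutidine, CH2Cl2, −78 °C
Reagents that add atoms: tert-butyldimethylsilyl triflate CC(C)(C)[Si](C)(C)OS(=O)(=O)C(F)(F)F
Why: Low-temperature silylation of the aldol hydroxyl prevents retro-aldol and β-elimination and masks the C7 oxygen, so that later only the hemiketal oxygen can bind lead.

Step 16
Reactants: 21 C7 silyl ether
Product: 23 C5-tributylstannyl oxadecalin hemiketal, via δ-hydroxy ketone 22 (not isolated)
Conditions: HF·pyridine, pyridine, THF, 0 °C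
Reagents that add atoms: none
Why: Buffered HF·pyridine should cleave the triethylsilyl ether selectively over the three secondary TBS ethers, and the δ-hydroxy ketone closes by ring–chain tautomerism to the six-membered hemiketal, whose C1 configuration is set thermodynamically and erased in step 17.

Step 17
Reactants: 23 C5-tributylstannyl oxadecalin hemiketal
Product: 25 protected (5E)-ten-membered enolide, via lead alkoxide 24 (not isolated)
Conditions: Pb(OAc)4, benzene, 80 °C
Reagents that add atoms: none
Why: Ligand exchange of the hemiketal hydroxyl on tetravalent lead gives alkoxide 24; its O–Pb bond ionises to divalent lead while the C1–C6 σ bond becomes the lactone carbonyl and the antiperiplanar C5–Sn bond supplies the electrons for the C5=C6 π bond, releasing Bu3SnOAc, which is a heterolytic 1,4- (Grob-type) fragmentation whose closest known counterpart is the Pb(OAc)4 fragmentation of γ-stannyl alcohols and hemiketals made by stannyl-anion/enolate three-component coupling on cyclohexenones. The ten-membered ring is not closed end to end: it arises by ring expansion when the bond shared by the cyclohexane and the tetrahydropyran is cut, so no medium-ring cyclisation entropy or transannular strain is paid in a ring-closing transition state. No stereocentre is created; C1, C5 and C6 are destroyed and C3, C4, C7, C8 and C9 are untouched. The step needs E geometry and a single trigger site: E follows from the chair in which the equatorial C5–Sn bond is antiperiplanar to C1–C6 and C4 is anti to C7 across C5–C6, and the C7 oxygen is silylated so that only the hemiketal oxygen can bind lead (a free C7–OH would be a second γ-stannyl alcohol).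

Step 18
Reactants: 25 protected (5E)-enolide
Product: 26 C8 alcohol (3,4,7-tris-TBS enolide)
Conditions: DDQ, CH2Cl2/pH 7 buffer, 0 °C to rt
Reagents that add atoms: none
Why: Oxidative PMB cleavage by DDQ (benzylic oxocarbenium ion hydrolysed by water) frees C8–OH; silyl ethers, the lactone and the disubstituted olefin should be inert.

Step 19
Reactants: 27 (R)-2-methylbutanoic acid
Product: 28 (R)-2-methylbutan-1-ol
Conditions: LiAlH4, Et2O, 0 °C to rt
Reagents that add atoms: none
Why: Hydride reduction of the carboxylic acid proceeds through the carboxylate and does not epimerise the α-stereocentre.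

Step 20
Reactants: 28 (R)-2-methylbutan-1-ol
Product: 30 ethyl (R,E)-2,4-dimethylhex-2-enoate, via (R)-2-methylbutanal 29 (not isolated)
Conditions: PhI(OAc)2, TEMPO (cat.), CH2Cl2, rt; then Ph3P=C(Me)CO2Et, rt
Reagents that add atoms: ethyl 2-(triphenylphosphoranylidene)propanoate CCOC(=O)C(C)=P(c1ccccc1)(c1ccccc1)c1ccccc1
Why: One-pot oxoammonium oxidation and Wittig olefination avoids isolating the volatile, epimerisable α-branched aldehyde, and the stabilised α-methyl ylide gives the (E)-trisubstituted enoate.

Step 21
Reactants: 30 ethyl (R,E)-2,4-dimethylhex-2-enoate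
Product: 31 (R,E)-2,4-dimethylhex-2-enoic acid
Conditions: LiOH, THF/MeOH/H2O, 50 °C; then 1 M HCl
Reagents that add atoms: lithium hydroxide [Li+].[OH-]
Why: Saponification; the γ-stereocentre is not acidic enough under hydroxide to epimerise.

Step 22
Reactants: 31 (R,E)-2,4-dimethylhex-2-enoic acid; 26 C8 alcohol
Product: 33 C8 ester (3,4,7-tris-TBS), via mixed anhydride 32 (not isolated)
Conditions: 2,4,6-Cl3C6H2COCl, Et3N, THF, rt; then 26, DMAP, toluene, rt
Reagents that add atoms: none
Why: Yamaguchi esterification through the mixed anhydride acylates the hindered secondary C8–OH under DMAP catalysis without isomerising the (E)-enoate.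

Step 23
Reactants: 33 C8 ester (3,4,7-tris-TBS)
Product: 34 triol (5E-olefin, free 3-, 4- and 7-OH)
Conditions: HF·pyridine, pyridine, THF, 0 °C to rt
Reagents that add atoms: none
Why: Fluoride-mediated cleavage of all three silyl ethers under buffered, weakly acidic conditions, which should avoid acyl migration from O8 to O7 and translactonisation onto O4.

Step 24
Reactants: 34 triol
Product: 35 CNP0548321.2
Conditions: Ti(OiPr)4, D-(−)-diisopropyl tartrate, tBuOOH, 4 Å MS, CH2Cl2, −20 °C
Reagents that add atoms: tert-butyl hydroperoxide CC(C)(C)OO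
Why: Sharpless titanium–tartrate epoxidation directed by the allylic C7–OH: with D-(−)-tartrate the C7 carbinol has the fast-reacting configuration and gives the erythro (anti) epoxy alcohol, which is the 5R,6R epoxide, while the C4 carbinol is the slow-reacting configuration for this tartrate and would in any case direct the reagent to the same olefin face.

**Compound list**

1 | (−)-quinic acid | C1[C@H]([C@H]([C@@H](C[C@@]1(C(=O)O)O)O)O)O | starting material
2 | methyl quinate 4,5-BDA diacetal (ketal carbons S,S) | COC(=O)[C@]1(O)C[C@@H](O)[C@H]2O[C@](C)(OC)[C@@](C)(OC)O[C@@H]2C1 | intermediate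
3 | BDA-protected triol (1-hydroxymethyl) | OC[C@]1(O)C[C@@H](O)[C@H]2O[C@](C)(OC)[C@@](C)(OC)O[C@@H]2C1 | intermediate
4 | BDA-protected 3-hydroxycyclohexanone | O=C1C[C@@H](O)[C@H]2O[C@](C)(OC)[C@@](C)(OC)O[C@@H]2C1 | intermediate
5 | mesylate of 4 (not isolated) | O=C1C[C@@H](OS(C)(=O)=O)[C@H]2O[C@](C)(OC)[C@@](C)(OC)O[C@@H]2C1 | intermediate
6 | BDA-protected (4R,5R)-4,5-dihydroxycyclohex-2-en-1-one | O=C1C=C[C@H]2O[C@](C)(OC)[C@@](C)(OC)O[C@@H]2C1 | intermediate
7 | (4R,5R)-4,5-dihydroxycyclohex-2-en-1-one | O=C1C=C[C@@H](O)[C@H](O)C1 | intermediate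
8 | (4R,5R)-4,5-bis(tert-butyldimethylsilyloxy)cyclohex-2-en-1-one | O=C1C=C[C@@H](O[Si](C)(C)C(C)(C)C)[C@H](O[Si](C)(C)C(C)(C)C)C1 | intermediate
9 | (E)-oct-2-en-1-ol | CCCCC/C=C/CO | starting material
10 | (2S,3S)-2,3-epoxyoctan-1-ol | CCCCC[C@@H]1O[C@H]1CO | intermediate
11 | (2S,3R)-1,2-dihydroxyoctan-3-yl benzoate | OC[C@H](O)[C@H](OC(=O)c1ccccc1)CCCCC | intermediate
12 | (1R)-1-[(4S)-2-(4-methoxyphenyl)-1,3-dioxolan-4-yl]hexyl benzoate (acetal carbon unassigned, mixture) | COc1ccc(cc1)C2OC[C@H](O2)[C@H](OC(=O)c3ccccc3)CCCCC | intermediate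
13 | (1R)-1-[(4S)-2-(4-methoxyphenyl)-1,3-dioxolan-4-yl]hexan-1-ol | COc1ccc(cc1)C2OC[C@H](O2)[C@H](O)CCCCC | intermediate
14 | triethylsilyl ether of 13 | COc1ccc(cc1)C2OC[C@H](O2)[C@H](O[Si](CC)(CC)CC)CCCCC | intermediate
15 | (2S,3R)-2-(4-methoxybenzyloxy)-3-(triethylsilyloxy)octan-1-ol | OC[C@H](OCc1ccc(OC)cc1)[C@H](O[Si](CC)(CC)CC)CCCCC | intermediate
16 | (2R,3R)-2-(4-methoxybenzyloxy)-3-(triethylsilyloxy)octanal | O=C[C@H](OCc1ccc(OC)cc1)[C@H](O[Si](CC)(CC)CC)CCCCC | intermediate
17 | tributyltin hydride | CCCC[SnH](CCCC)CCCC | starting material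
18 | tributylstannyllithium (not isolated) | [Li][Sn](CCCC)(CCCC)CCCC | intermediate
19 | lithium enolate, C5-stannyl, 3,4-bis-TBS (not isolated) | [Li]OC1=C[C@H]([Sn](CCCC)(CCCC)CCCC)[C@@H](O[Si](C)(C)C(C)(C)C)[C@H](O[Si](C)(C)C(C)(C)C)C1 | intermediate
20 | stannyl aldol ketone: cyclohexanone C1–C6 with OTBS at C3 and C4, SnBu3 at C5, side chain C7(OH)–C8(OPMB)–C9(OTES)–pentyl at C6; all-trans on the ring, 6,7-anti, 7,8-anti, 8,9-anti | O=C1[C@@H]([C@H](O)[C@H](OCc2ccc(OC)cc2)[C@H](O[Si](CC)(CC)CC)CCCCC)[C@H]([Sn](CCCC)(CCCC)CCCC)[C@@H](O[Si](C)(C)C(C)(C)C)[C@H](O[Si](C)(C)C(C)(C)C)C1 | intermediate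
21 | C7 tert-butyldimethylsilyl ether of 20 | O=C1[C@@H]([C@H](O[Si](C)(C)C(C)(C)C)[C@H](OCc2ccc(OC)cc2)[C@H](O[Si](CC)(CC)CC)CCCCC)[C@H]([Sn](CCCC)(CCCC)CCCC)[C@@H](O[Si](C)(C)C(C)(C)C)[C@H](O[Si](C)(C)C(C)(C)C)C1 | intermediate
22 | δ-hydroxy ketone (C9–OH free, not isolated) | O=C1[C@@H]([C@H](O[Si](C)(C)C(C)(C)C)[C@H](OCc2ccc(OC)cc2)[C@H](O)CCCCC)[C@H]([Sn](CCCC)(CCCC)CCCC)[C@@H](O[Si](C)(C)C(C)(C)C)[C@H](O[Si](C)(C)C(C)(C)C)C1 | intermediate
23 | C5-tributylstannyl oxadecalin hemiketal (trans-fused; 3,4,7-tris-OTBS, 8-OPMB, 9-pentyl; Sn and C7 equatorial on the carbocycle) | CCCCC[C@H]1O[C@@]2(O)C[C@@H](O[Si](C)(C)C(C)(C)C)[C@H](O[Si](C)(C)C(C)(C)C)[C@@H]([Sn](CCCC)(CCCC)CCCC)[C@@H]2[C@H](O[Si](C)(C)C(C)(C)C)[C@@H]1OCc1ccc(OC)cc1 | intermediate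
24 | triacetoxylead alkoxide of hemiketal 23 (not isolated) | CCCCC[C@H]1O[C@@]2(O[Pb](OC(C)=O)(OC(C)=O)OC(C)=O)C[C@@H](O[Si](C)(C)C(C)(C)C)[C@H](O[Si](C)(C)C(C)(C)C)[C@@H]([Sn](CCCC)(CCCC)CCCC)[C@@H]2[C@H](O[Si](C)(C)C(C)(C)C)[C@@H]1OCc1ccc(OC)cc1 | intermediate
25 | protected (5E)-ten-membered enolide (3,4,7-tris-OTBS, 8-OPMB, 9-pentyl; C3, C4, C7, C8, C9 as in the target) | CCCCC[C@H]1OC(=O)C[C@@H](O[Si](C)(C)C(C)(C)C)[C@H](O[Si](C)(C)C(C)(C)C)/C=C/[C@H](O[Si](C)(C)C(C)(C)C)[C@@H]1OCc1ccc(OC)cc1 | intermediate
26 | C8 alcohol (3,4,7-tris-OTBS enolide) | CCCCC[C@H]1OC(=O)C[C@@H](O[Si](C)(C)C(C)(C)C)[C@H](O[Si](C)(C)C(C)(C)C)/C=C/[C@H](O[Si](C)(C)C(C)(C)C)[C@@H]1O | intermediate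
27 | (R)-2-methylbutanoic acid | CC[C@@H](C)C(=O)O | starting material
28 | (R)-2-methylbutan-1-ol | CC[C@@H](C)CO | intermediate
29 | (R)-2-methylbutanal (not isolated) | CC[C@@H](C)C=O | intermediate
30 | ethyl (R,E)-2,4-dimethylhex-2-enoate | CCOC(=O)/C(C)=C/[C@H](C)CC | intermediate
31 | (R,E)-2,4-dimethylhex-2-enoic acid | OC(=O)/C(C)=C/[C@H](C)CC | intermediate
32 | mixed anhydride of 31 with 2,4,6-trichlorobenzoic acid (not isolated) | O=C(OC(=O)c1c(Cl)cc(Cl)cc1Cl)/C(C)=C/[C@H](C)CC | intermediate
33 | C8 (R,E)-2,4-dimethylhex-2-enoate of 26 (3,4,7-tris-OTBS) | CCCCC[C@H]1OC(=O)C[C@@H](O[Si](C)(C)C(C)(C)C)[C@H](O[Si](C)(C)C(C)(C)C)/C=C/[C@H](O[Si](C)(C)C(C)(C)C)[C@@H]1OC(=O)/C(C)=C/[C@H](C)CC | intermediate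
34 | triol (5E-olefin, 3-, 4-, 7-OH free, C8 ester) | CCCCC[C@H]1OC(=O)C[C@@H](O)[C@H](O)/C=C/[C@H](O)[C@@H]1OC(=O)/C(C)=C/[C@H](C)CC | intermediate
35 | CNP0548321.2 | CCCCC[C@H]1OC(=O)C[C@@H](O)[C@H](O)[C@H]2O[C@@H]2[C@H](O)[C@@H]1OC(=O)/C(C)=C/[C@H](C)CC | target

**Count**

Total steps: 24. Longest linear sequence: 15 steps (steps 7–13, 14–18, 22–24).

**Steps most likely to fail**

Step 14. What may go wrong: tin may add with poor facial selectivity (partly syn to the C4 silyl ether), and the lithium aldol may show low simple diastereoselection or revert (retro-aldol) before the quench, giving mixtures at C6/C7. Fallback: setting out again from enone 8 and stannyllithium 18, the enolate 19 would be trapped with Me3SiCl to give the trimethylsilyl enol ether F1, which can be isolated and freed from any C5 epimer. Silicon-to-boron exchange with Bu2BOTf in CH2Cl2 would then give the dibutylboron enolate F2, and addition of aldehyde 16 at −78 °C (buffered methanol work-up without peroxide) should return to aldol 20. The boron aldol has a tighter chair transition state (stronger 6,7-anti preference) and a non-chelating metal (7,8-anti), and the aldolate is held as a borinate, which suppresses retro-aldol.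

Step 17. What may go wrong: too little of the closed hemiketal may be present at equilibrium (the C7 silyloxy group is axial on the tetrahydropyran), so that lead tetraacetate reacts slowly or attacks elsewhere, and E control could erode if a stepwise pathway takes over. Fallback: from hemiketal 23, H2O2 with catalytic AcOH in THF would add to the ketone tautomer and close to the hydroperoxy ketal F3, which traps the bicyclic form. Treatment with FeSO4 and Cu(OAc)2 in MeOH would cleave the O–O bond to the alkoxy radical, β-scission of C1–C6 gives the lactone and a C6 radical, and this radical ejects the β-stannyl group to form the C5=C6 olefin, coming back to the route at enolide 25. This is the known iron/copper-mediated alkoxy-radical fragmentation of α-alkoxy hydroperoxides used for macrolide ring expansion, a homolytic instead of heterolytic trigger.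

Step 24. What may go wrong: the free 3,4-diol may sequester titanium and displace the tartrate, slowing the reaction and eroding facial control, and the ring conformation may shield the required olefin face from the bound reagent. Fallback: from the fully silylated ester 33, a Shi epoxidation (D-fructose-derived ketone, KHSO5, K2CO3, MeCN/dimethoxymethane/H2O, 0 °C) would epoxidise the trans-disubstituted olefin under reagent control, with no free hydroxyl involved, in the sense that corresponds to the 5R,6R epoxide, giving the tris-silyl epoxide F4. HF·pyridine buffered with pyridine in THF would then remove the three silyl ethers and arrive directly at target 35.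

Further compounds
F1 | step 14 | trimethylsilyl enol ether of the C5-stannyl 3,4-bis-TBS cyclohexanone | C[Si](C)(C)OC1=C[C@H]([Sn](CCCC)(CCCC)CCCC)[C@@H](O[Si](C)(C)C(C)(C)C)[C@H](O[Si](C)(C)C(C)(C)C)C1
F2 | step 14 | dibutylboron enolate of the C5-stannyl 3,4-bis-TBS cyclohexanone | CCCCB(CCCC)OC1=C[C@H]([Sn](CCCC)(CCCC)CCCC)[C@@H](O[Si](C)(C)C(C)(C)C)[C@H](O[Si](C)(C)C(C)(C)C)C1
F3 | step 17 | hydroperoxy ketal of 23 (OOH in place of the hemiketal OH) | CCCCC[C@H]1O[C@@]2(OO)C[C@@H](O[Si](C)(C)C(C)(C)C)[C@H](O[Si](C)(C)C(C)(C)C)[C@@H]([Sn](CCCC)(CCCC)CCCC)[C@@H]2[C@H](O[Si](C)(C)C(C)(C)C)[C@@H]1OCc1ccc(OC)cc1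
F4 | step 24 | 3,4,7-tris-TBS ether of the target (5R,6R-epoxide) | CCCCC[C@H]1OC(=O)C[C@@H](O[Si](C)(C)C(C)(C)C)[C@H](O[Si](C)(C)C(C)(C)C)[C@H]2O[C@@H]2[C@H](O[Si](C)(C)C(C)(C)C)[C@@H]1OC(=O)/C(C)=C/[C@H](C)CC
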